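The rate constants were set for the occasion; no experiment stands behind them.

The leftover came first when your note arrived with the hunch that a richer charge leaves more target in the mix. In north-west the 0.060 M of starting material stood above the 0.0190 M of partner, and the two react one to one, so partner was the limiting reagent there and 68.3% of the starting material had no partner to react with.

in all of them: partner 0.0190 M; time 8.0 h
- south: starting material 0.0020 M
- north-east: starting material 0.0060 M
- south-east: starting material 0.020 M
- north-west: starting material 0.060 M

    target ⇌ isomer of the product (K1 = 3.0, k1 = 0.30 h⁻¹)
    starting material + partner + target → 2 target (k2 = 12000 L² mol⁻² h⁻¹)
    starting material + partner → target (k3 = 0.029 L mol⁻¹ h⁻¹)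

* share of target in all that became target or isomer of the product for south, north-east, south-east, north-west, in this order
* how the row runs (rises, then falls / falls, then rises / rises all the way / falls all the way / hardly changes)

- "hardly changes" means that all values lie within two and a half points (for a concentration: within two and a half percent of the largest)
- run time (south): 8.0 h

For your quick number I compared two rates at the moment of charging, and began with south:

r = 12000 L² mol⁻² h⁻¹ × 0.0020 M × 0.0190 M / 0.30 h⁻¹ = 1.52

This r, the rate at which one target molecule makes a new one over the rate at which it passes forward to the isomer, came out as follows for the richer flasks:

north-east: 4.56
south-east: 15.2
north-west: 45.6

Then I asked how the comparison drifts. Each autocatalytic turn consumes starting material and partner, so r shrinks with their product. While r stays above 1, making beats the forward loss. Once r has sunk, target and isomer relax towards the equilibrium share of target, 25.0%, with a half-life of 1.73 h, short against the 8.0 h of the run.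

So I committed to a shape without percentages. South to north-east should rise, as you guessed, since r was higher in north-east. South-east and north-west, with r far above south's, should burn through early and sit near 25.0%.

The forecast gave 59%, 67%, 32% and 29%, shape rises, then falls, on the ground that “the share stays high only while fresh target is still forming”.

The flasks gave 58.7%, 64.4%, 34.8% and 29.1%, shape rises, then falls, with the turn at 0.0045 M of starting material. In south, target was still being made 2.16 times faster than it was used up at 8.00 h. Put to the amounts standing at 8.00 h, r was 1.49 in south and 1.23 in north-east. In south-east it was 0.0789, with partner at 5.22% of its charge and target at 31.3%.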